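**Retrosynthetic overview**
- The strategy rests on the benzene ring (ring A, C1–C6): C3 and C4 carry the adjacent hydroxyls and C1 the propanoate chain, so C2–C3–C4–C5 map onto a 2,3-dioxygenated buta-1,3-diene and C1–C6 onto a two-carbon dienophile.
- Catechol ⇐ enolization of a 5-substituted cyclohex-3-ene-1,2-dione ⇐ E1cB loss of HNO2 from a trans-4-alkyl-5-nitrocyclohexane-1,2-dione ⇐ bromine oxidation of the ene-diol bis(silyl ether).
- Ene-diol bis(silyl ether) ⇐ [4+2] cycloaddition forming C1–C2 and C5–C6 from 2,3-bis(trimethylsilyloxy)buta-1,3-diene and hexadecyl (E)-5-nitropent-4-enoate; this is the only ring-forming event.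
- The cycloadduct is at the ene-diol (acyloin) oxidation level, two hydrogens above the arene even after HNO2 is lost, and its nitro group has no acidic β-hydrogen; oxidation to the 1,2-dione supplies the missing unsaturation and places the nitro group β to a carbonyl before the elimination.
- Nitroalkene ⇐ dehydration of the Henry adduct of hexadecyl 4-oxobutanoate ⇐ ozonolysis of hexadecyl pent-4-enoate; diene ⇐ double O-silylation of butane-2,3-dione.

Key step: step 6

Assumption: the target is achiral, so the two stereocentres created in the cycloaddition are carried as a racemic trans pair and are destroyed on aromatization.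

**Step 1**
Reactants: 1 hexadecan-1-ol; 2 pent-4-enoic acid
Product: 3 hexadecyl pent-4-enoate
Conditions: TsOH·H2O (cat.), PhMe, reflux, Dean–Stark
Reagents that add atoms: none
Why: Fischer esterification driven to completion by azeotropic removal of water, under which the isolated terminal alkene is inert and no stereocentre is involved.

**Step 2**
Reactants: 3 hexadecyl pent-4-enoate
Product: 5 hexadecyl 4-oxobutanoate, via secondary ozonide 4 (not isolated)
Conditions: O3, DCM, −78 °C; then PPh3, −78 °C to rt
Reagents that add atoms: ozone, [O-][O+]=O
Why: Ozonolysis with reductive work-up (dipolar cycloaddition of ozone, Criegee rearrangement to the ozonide, reduction by the phosphine) should cleave the only alkene to the aldehyde without touching the ester; the racemic ozonide centre is lost on reduction.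

**Step 3**
Reactants: 5 hexadecyl 4-oxobutanoate; 6 nitromethane
Product: 7 hexadecyl 4-hydroxy-5-nitropentanoate (racemic)
Conditions: 6 (10 equiv), Et3N (0.3 equiv), THF, 0 °C to rt; AcOH quench
Reagents that add atoms: none
Why: Henry (nitroaldol) reaction in which the amine-generated nitronate adds to the unhindered aliphatic aldehyde; the carbinol centre forms without control and is removed in step 4, and catalytic weak base at low temperature should keep the γ-hydroxy ester from lactonizing.

**Step 4**
Reactants: 7 hexadecyl 4-hydroxy-5-nitropentanoate
Product: 9 hexadecyl (E)-5-nitropent-4-enoate, via mesylate 8 (not isolated)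
Conditions: MsCl (1.2 equiv), Et3N (2.5 equiv), DCM, −20 to 0 °C
Reagents that add atoms: none
Why: O-mesylation followed by E1cB elimination through the nitronate is the standard dehydration of β-nitro alcohols and should give the conjugated nitroalkene in its thermodynamically preferred E geometry, provided the base is quenched cold to avoid deconjugation.

**Step 5**
Reactants: 10 butane-2,3-dione
Product: 12 2,3-bis(trimethylsilyloxy)buta-1,3-diene, via monosilyl enol ether 11 (not isolated)
Conditions: TMSOTf (2.2 equiv), Et3N (2.5 equiv), Et2O, 0 °C to rt; distillation
Reagents that add atoms: trimethylsilyl trifluoromethanesulfonate (TMSOTf), C[Si](C)(C)OS(=O)(=O)C(F)(F)F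
Why: Double enol silylation of a 1,2-diketone by silyl triflate and amine (soft enolization), in which each acetyl group can enolize only towards its methyl group, so the 2,3-dioxygenated diene is the sole possible bis(enol ether).

**Step 6**
Reactants: 9 hexadecyl (E)-5-nitropent-4-enoate; 12 2,3-bis(trimethylsilyloxy)buta-1,3-diene
Product: 13 hexadecyl 3-[(1R*,6R*)-6-nitro-3,4-bis(trimethylsilyloxy)cyclohex-3-en-1-yl]propanoate (trans, racemic)
Conditions: 12 (2.5 equiv), PhMe, 110 °C, sealed tube, Ar, base-washed glass; evaporation of excess 12, used crude
Reagents that add atoms: none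
Why: The diene, whose HOMO is raised by two silyloxy groups, and the electron-poor nitroalkene should combine in a concerted, suprafacial, normal-demand [4+2] cycloaddition, the known Diels–Alder reaction of nitroalkenes with 2-silyloxydienes. The six-membered carbocycle closes in one intermolecular event in which bonds C1–C2 and C5–C6 form together across the s-cis diene. The stereocentres C1 and C6 are set trans by transfer of the E geometry of the dienophile through suprafacial addition; the diene termini are unsubstituted, so no endo/exo question arises, and the racemic outcome is acceptable because both centres vanish on aromatization. Regioselectivity is not at stake because the diene is C2-symmetric. The selectivity needed is carbon–carbon cycloaddition over silyl-transfer (Mukaiyama–Michael) addition and over hetero-cycloaddition through the C=C–N=O unit, and it is secured by the absence of any Lewis acid, a nonpolar solvent and acid-free glassware. The ester and the alkyl chain are inert to neutral heating.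

**Step 7**
Reactants: 13 hexadecyl 3-[(1R*,6R*)-6-nitro-3,4-bis(trimethylsilyloxy)cyclohex-3-en-1-yl]propanoate
Product: 14 hexadecyl 3-[(1R*,2R*)-2-nitro-4,5-dioxocyclohexyl]propanoate (trans, racemic)
Conditions: Br2 (1.0 equiv), DCM, −78 °C; evaporation, used crude
Reagents that add atoms: none
Why: Oxidative desilylation of a 1,2-bis(trimethylsilyloxy)alkene by bromine (electrophilic bromination of the ene-diol ether, then loss of two bromotrimethylsilane) is the established route from such ethers to 1,2-diones; the nitro group, the ester and the two stereocentres should be untouched at −78 °C.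

**Step 8**
Reactants: 14 hexadecyl 3-[(1R*,2R*)-2-nitro-4,5-dioxocyclohexyl]propanoate
Product: 16 hexadecyl 3-(3,4-dihydroxyphenyl)propanoate, via cyclohexenedione 15 (not isolated)
Conditions: Et3N (1.5 equiv), THF, 0 °C to rt, Ar; pH 7 phosphate buffer
Reagents that add atoms: none
Why: E1cB elimination of nitrite from a β-nitro ketone (target numbering: C5–H is α to the C4 carbonyl, the nitro group sits on C6), followed by base-mediated keto–enol tautomerization of the resulting cyclohex-3-ene-1,2-dione, which is an isomer of the catechol and should aromatize irreversibly, erasing the C1 and C6 stereocentres.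

**Compound list**
1 | hexadecan-1-ol | CCCCCCCCCCCCCCCCO | starting material
2 | pent-4-enoic acid | C=CCCC(=O)O | starting material
3 | hexadecyl pent-4-enoate | CCCCCCCCCCCCCCCCOC(=O)CCC=C | intermediate
4 | hexadecyl 3-(1,2,4-trioxolan-3-yl)propanoate (secondary ozonide, racemic) | CCCCCCCCCCCCCCCCOC(=O)CCC1OCOO1 | intermediate
5 | hexadecyl 4-oxobutanoate | CCCCCCCCCCCCCCCCOC(=O)CCC=O | intermediate
6 | nitromethane | C[N+](=O)[O-] | starting material
7 | hexadecyl 4-hydroxy-5-nitropentanoate (racemic) | CCCCCCCCCCCCCCCCOC(=O)CCC(O)C[N+](=O)[O-] | intermediate
8 | hexadecyl 4-(methanesulfonyloxy)-5-nitropentanoate (racemic) | CCCCCCCCCCCCCCCCOC(=O)CCC(OS(C)(=O)=O)C[N+](=O)[O-] | intermediate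
9 | hexadecyl (E)-5-nitropent-4-enoate | CCCCCCCCCCCCCCCCOC(=O)CC/C=C/[N+](=O)[O-] | intermediate
10 | butane-2,3-dione | CC(=O)C(C)=O | starting material
11 | 3-(trimethylsilyloxy)but-3-en-2-one | CC(=O)C(=C)O[Si](C)(C)C | intermediate
12 | 2,3-bis(trimethylsilyloxy)buta-1,3-diene | C=C(O[Si](C)(C)C)C(=C)O[Si](C)(C)C | intermediate
13 | hexadecyl 3-[(1R*,6R*)-6-nitro-3,4-bis(trimethylsilyloxy)cyclohex-3-en-1-yl]propanoate (trans, racemic, one enantiomer drawn) | CCCCCCCCCCCCCCCCOC(=O)CC[C@@H]1CC(O[Si](C)(C)C)=C(O[Si](C)(C)C)C[C@H]1[N+](=O)[O-] | intermediate
14 | hexadecyl 3-[(1R*,2R*)-2-nitro-4,5-dioxocyclohexyl]propanoate (trans, racemic, one enantiomer drawn) | CCCCCCCCCCCCCCCCOC(=O)CC[C@@H]1CC(=O)C(=O)C[C@H]1[N+](=O)[O-] | intermediate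
15 | hexadecyl 3-(4,5-dioxocyclohex-2-en-1-yl)propanoate (racemic) | CCCCCCCCCCCCCCCCOC(=O)CCC1CC(=O)C(=O)C=C1 | intermediate
16 | hexadecyl 3-(3,4-dihydroxyphenyl)propanoate | CCCCCCCCCCCCCCCCOC(=O)CCc1ccc(O)c(O)c1 | target

**Step count**
Total: 8 steps. Longest linear sequence: 7 steps (steps 1, 2, 3, 4, 6, 7, 8); the diene is made in one step (step 5) on a side branch.

**Steps most likely to fail**

Step 6. The cycloaddition of a β-alkyl nitroalkene may be too slow at temperatures the diene tolerates. Desilylation or oligomerization of the diene, silyl-transfer Michael addition, or hetero-cycloaddition across the C=C–N=O unit could then outrun ring closure. The fallback gives up ring construction. It sets out from hexadecan-1-ol (1), which would be esterified with purchased 3-(3,4-dihydroxyphenyl)propanoic acid under TsOH·H2O (cat.), PhMe, reflux, Dean–Stark. It comes back to the route at the target 16. No compound outside the list is made on this path (F0).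

Step 8. The catechol is set free as an ammonium phenolate in the presence of nitrite. Oxidation by adventitious air, or nitrosation and oxidation by nitrous acid if the mixture turns acidic, may erode it to quinone-derived material. The fallback sets out from dione 14 and captures the arene in protected form as it is born. Ac2O, Et3N and DMAP (cat.) in DCM at 0 °C to rt should effect the same E1cB loss of nitrite and enolization while acetylating both phenols, giving hexadecyl 3-(3,4-diacetoxyphenyl)propanoate F1. After nitrite salts are washed out, N2H4·H2O in THF at 0 °C should cleave the two aryl acetates by aminolysis while the alkyl ester is left alone. This comes back to the route at 16.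

Step 3. The γ-hydroxy ester formed in the nitroaldol addition may lactonize with expulsion of hexadecanol, or revert by retro-Henry reaction on work-up. The fallback never forms the hydroxy ester. It sets out from alkene 3, which would take up nitryl iodide (AgNO2, I2, Et2O, rt), with the nitro group going to the terminal carbon, to give hexadecyl 4-iodo-5-nitropentanoate F2. Dehydroiodination with Et3N at 0 °C in the same flask should then return to the route at nitroalkene 9.

**Further compounds**
F0 | step 6 | none | none
F1 | step 8 | hexadecyl 3-(3,4-diacetoxyphenyl)propanoate | CCCCCCCCCCCCCCCCOC(=O)CCc1ccc(OC(C)=O)c(OC(C)=O)c1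
F2 | step 3 | hexadecyl 4-iodo-5-nitropentanoate | CCCCCCCCCCCCCCCCOC(=O)CCC(I)C[N+](=O)[O-]
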